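The numbers in the tables were computed from invented constants; the scatter is artificial.

Late readings tell you where not to look. At 5.00 h, both earlier runs hold less complex with one exchanged than at their highest readings.

| flask | starting complex | incoming ligand | scavenger | remark | time |
|---|---|---|---|---|---|
| green | 0.12 M | 0.12 M | 0.072 M (fed, over 10 min) | run made earlier |  |
| grey | 0.48 M | 0.12 M | 0.072 M (fed, over 10 min) | run made earlier |  |
| flask | 0.24 M | 0.120 M | 0.0720 M (fed, over 10 min) |  | 5.0 h |

| run | time / h | complex with one exchanged / % | starting complex / % |
|---|---|---|---|
| green | 0.0500 | 11.7 | 73.8 |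
| green | 0.133 | 16.5 | 50.2 |
| green | 0.333 | 16.3 | 28.1 |
| green | 0.833 | 11.6 | 13.6 |
| green | 2.00 | 9.0 | 8.7 |
| green | 5.00 | 9.3 | 3.0 |
| grey | 0.0500 | 8.2 | 53.5 |
| grey | 0.133 | 9.9 | 30.3 |
| grey | 0.333 | 10.8 | 15.0 |
| grey | 0.833 | 8.7 | 7.8 |
| grey | 2.00 | 9.1 | 2.3 |
| grey | 5.00 | 8.2 | 1.0 |

(scatter of a reading: 0.5 percentage points)

- the best time, 5.0 h at the latest, for complex with one exchanged
- the amount of complex with one exchanged, in percent of the starting complex charged, at that time
- the first time at which complex with one exchanged reaches 7.2 %, in the same percent, in min



Read the tables column against column. Green ends at 9.3 % and grey at 8.2 %, while their highest readings are 16.5 % at 0.133 h and 10.8 % at 0.333 h. So you look for an early peak in the flask too.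

Now take the starting complex column. In grey the limiting reagent is incoming ligand, 0.12 M against 0.48 M of starting complex. Yet by 0.0500 h grey has lost 0.223 M of starting complex, more than that ligand. So if one incoming ligand takes one starting complex, starting complex in grey has another way out. Grey's highest reading also stands below green's.

Green to grey is two doublings, so the peak factor is 0.809: the multiplier on the highest reading per doubling of c(starting complex), the other charges held. The flask has twice green's charge, so your reckoning gives 13.3 %. That stands above both late readings.

The forecast says 13.5 % at 0.2 h, slightly above your figure, and 1.9 min for the first time asked. It holds that “the early peak is the optimum”.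

The flask gives 14.3 % at 0.205 h, and it reaches 7.2 % at 1.67 min.

    2 starting complex → homo dimer (k = 0.240 M⁻¹ min⁻¹)
    complex with one exchanged + incoming ligand → over-reaction product (k = 0.540 M⁻¹ min⁻¹)
    scavenger + leaving ligand → scavenged by-product (k = 2.10 M⁻¹ min⁻¹)
    starting complex + incoming ligand → leaving ligand + complex with one exchanged (k = 0.520 M⁻¹ min⁻¹)
    complex with one exchanged + incoming ligand → leaving ligand + complex with two exchanged (k = 0.620 M⁻¹ min⁻¹)
    complex with two exchanged + incoming ligand → leaving ligand + complex with three exchanged (k = 0.510 M⁻¹ min⁻¹)
    leaving ligand + incoming ligand ⇌ idle adduct, settled at all times (K = 7.60 M⁻¹)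

On this flask, the factor 0.809 gave 13.3 %, which is 1.00 percentage point under the result. Now take the neighbouring flask with 0.96 M of starting complex, the other charges as in the recipe. It has twice grey's charge, so the same step gives 8.74 %. That flask gives 6.69 %, less than the reckoning. It carries 0.125 equiv of incoming ligand. After 5.00 h, complex with one exchanged stands at 6.32 %, and homo dimer holds 90.0 % of the starting complex charged.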